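The synthesis rests on opening the 1,2-dioxane ring at both of its C–O bonds, O2–C3 and O1–C6, which leads back to an acyclic (3E,5Z)-diene and dioxygen. Singlet oxygen adds across the diene termini and in one operation closes the peroxide ring and creates the C3 and C6 stereocentres. The feature exploited is the cis relation between the C6 methyl group and the C3 branch on the dioxane ring, which is written into the diene geometry, while the existing C2 stereocentre selects the π-face. The precursor is a nine-carbon diene carrying a silyl ether at each end; the trimethylcyclohexene unit, itself a substrate for singlet oxygen, is joined later.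

Key step: step 9

Remark: the diene chain is numbered C1 (silyloxymethyl carbon) to C9 and the ring atoms O1, O2, C3 (bearing the C2 branch) to C6 (bearing the methyl group); neryl acetate, (2S)-3-bromo-2-methylpropan-1-ol and dihydro-β-ionone are assumed to be purchased as such.

Step 1
Reactants: 1 neryl acetate
Product: 3 (2Z)-6-hydroxy-3-methylhex-2-en-1-yl acetate, via acetoxy aldehyde 2 (not isolated)
Conditions: O3, CH2Cl2/MeOH, Sudan Red 7B as end-point indicator, −78 °C; then NaBH4, −78 → 0 °C
Reagents that add atoms: ozone, [O-][O+]=O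
Why: Chemoselective ozonolysis with reductive work-up: the isopropylidene alkene is more electron-rich than the alkene deactivated by the allylic acetate, so ozone dosed to the dye end-point should cleave only the former, and NaBH4 reduces the peroxidic products and aldehyde 2 to the primary alcohol.

Step 2
Reactants: 3 (2Z)-6-hydroxy-3-methylhex-2-en-1-yl acetate
Product: 4 (2Z)-6-(tert-butyldiphenylsilyloxy)-3-methylhex-2-en-1-yl acetate
Conditions: TBDPSCl, imidazole, DMF, 0 °C → rt
Reagents that add atoms: tert-butyl(chloro)diphenylsilane, CC(C)(C)[Si](Cl)(c1ccccc1)c1ccccc1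
Why: Silyl ether formation at the primary alcohol; the robust TBDPS group is chosen because it must outlast the TBS ether at the other chain end.

Step 3
Reactants: 4 (2Z)-6-(tert-butyldiphenylsilyloxy)-3-methylhex-2-en-1-yl acetate
Product: 5 (2Z)-6-(tert-butyldiphenylsilyloxy)-3-methylhex-2-en-1-ol
Conditions: K2CO3 (cat.), MeOH, rt
Reagents that add atoms: none
Why: Base-catalysed transesterification of the acetate with methanol, which leaves the silyl ether and the alkene geometry unchanged.

Step 4
Reactants: 5 (2Z)-6-(tert-butyldiphenylsilyloxy)-3-methylhex-2-en-1-ol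
Product: 6 (2Z)-6-(tert-butyldiphenylsilyloxy)-3-methylhex-2-enal
Conditions: activated MnO2 (excess), CH2Cl2, 0 °C → rt, dark
Reagents that add atoms: none
Why: Allylic oxidation with MnO2 stops at the enal under neutral heterogeneous conditions, under which the Z-trisubstituted alkene should not isomerise.

Step 5
Reactants: 7 (2S)-3-bromo-2-methylpropan-1-ol
Product: 8 [(2S)-3-bromo-2-methylpropoxy](tert-butyl)dimethylsilane
Conditions: TBSCl, imidazole, CH2Cl2, 0 °C → rt
Reagents that add atoms: tert-butyl(chloro)dimethylsilane, CC(C)(C)[Si](C)(C)Cl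
Why: Silyl ether formation at the primary alcohol; the stereocentre is not a reacting centre and the primary bromide is untouched.

Step 6
Reactants: 8 [(2S)-3-bromo-2-methylpropoxy](tert-butyl)dimethylsilane
Product: 9 5-{[(2S)-3-(tert-butyldimethylsilyloxy)-2-methylpropyl]sulfanyl}-1-phenyl-1H-tetrazole
Conditions: 1-phenyl-1H-tetrazole-5-thiol, K2CO3, DMF, 60 °C
Reagents that add atoms: 1-phenyl-1H-tetrazole-5-thiol, Sc1nnnn1-c1ccccc1
Why: SN2 displacement of the primary bromide by the soft tetrazole thiolate (S-alkylation), with the neighbouring stereocentre keeping its configuration.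

Step 7
Reactants: 9 5-{[(2S)-3-(tert-butyldimethylsilyloxy)-2-methylpropyl]sulfanyl}-1-phenyl-1H-tetrazole
Product: 10 5-{[(2S)-3-(tert-butyldimethylsilyloxy)-2-methylpropyl]sulfonyl}-1-phenyl-1H-tetrazole
Conditions: (NH4)6Mo7O24·4H2O (cat.), 30% H2O2, EtOH, 0 °C → rt
Reagents that add atoms: hydrogen peroxide, OO
Why: Molybdate-catalysed oxidation of the sulfide to the sulfone, conditions under which a primary TBS ether is expected to survive.

Step 8
Reactants: 10 5-{[(2S)-3-(tert-butyldimethylsilyloxy)-2-methylpropyl]sulfonyl}-1-phenyl-1H-tetrazole + 6 (2Z)-6-(tert-butyldiphenylsilyloxy)-3-methylhex-2-enal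
Product: 12 (2R,3E,5Z)-1-(tert-butyldimethylsilyloxy)-9-(tert-butyldiphenylsilyloxy)-2,6-dimethylnona-3,5-diene, via potassiated sulfone 11 (not isolated)
Conditions: 10, KN(SiMe3)2, DME, −78 °C; then 6, −78 °C → rt
Reagents that add atoms: none
Why: Julia–Kocienski olefination: carbanion 11 adds to the aldehyde, Smiles rearrangement and loss of SO2 and tetrazololate give the alkene, the potassium base in DME favouring the E-isomer at C3=C4, while the Z-alkene of 6 and the non-acidic C2 centre are carried over unchanged.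

Step 9
Reactants: 12 (2R,3E,5Z)-1-(tert-butyldimethylsilyloxy)-9-(tert-butyldiphenylsilyloxy)-2,6-dimethylnona-3,5-diene
Product: 13 (3S,6R)-3-[(2S)-1-(tert-butyldimethylsilyloxy)propan-2-yl]-6-[3-(tert-butyldiphenylsilyloxy)propyl]-6-methyl-3,6-dihydro-1,2-dioxine
Conditions: O2, tetraphenylporphyrin (cat.), white LED, CH2Cl2, −78 °C
Reagents that add atoms: dioxygen, O=O
Why: Sensitised singlet oxygen acts as a two-electron dienophile toward the s-cis conformer of 12 and forms O2–C3 and O1–C6 in a concerted suprafacial [4+2] cycloaddition, the closest known reaction type being the endoperoxidation of acyclic 1,3-dienes by singlet oxygen. The six-membered 3,6-dihydro-1,2-dioxine ring is closed by this cycloaddition, both ring bonds arising in the same event and not by cyclisation of a tethered nucleophile. The relative configuration of C3 and C6 is controlled by the diene geometry: the E-alkene turns the C2 branch outward and the Z-alkene turns the C6 methyl outward, so both should come to lie on one face of the ring. The absolute sense (3S,6R) is controlled by the C2 stereocentre: with C2–H lying in the diene plane, oxygen should approach from the side of the small methyl group and away from the silyloxymethyl group, a moderate preference, so the (3R,6S) isomer is expected as a minor product to be removed by chromatography. The step needs cycloaddition to win over the ene reaction and dioxetane formation at the trisubstituted C5=C6 alkene; the E-configured C3=C4 alkene, which leaves only hydrogen pointing inward at C3 and keeps the s-cis conformer within reach, together with the aprotic solvent and low temperature should secure this, and no other alkene that reacts with singlet oxygen is present at this stage.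

Step 10
Reactants: 13 (3S,6R)-3-[(2S)-1-(tert-butyldimethylsilyloxy)propan-2-yl]-6-[3-(tert-butyldiphenylsilyloxy)propyl]-6-methyl-3,6-dihydro-1,2-dioxine
Product: 14 (3S,6R)-3-[(2S)-1-(tert-butyldimethylsilyloxy)propan-2-yl]-6-[3-(tert-butyldiphenylsilyloxy)propyl]-6-methyl-1,2-dioxane
Conditions: KO2CN=NCO2K (excess), AcOH, CH2Cl2, 0 °C → rt
Reagents that add atoms: none
Why: Diimide reduction: diimide released from the azodicarboxylate salt delivers two hydrogen atoms to the cis-disubstituted ring alkene through a cyclic transition state and does not cleave the O–O bond, which catalytic hydrogenation would.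

Step 11
Reactants: 14 (3S,6R)-3-[(2S)-1-(tert-butyldimethylsilyloxy)propan-2-yl]-6-[3-(tert-butyldiphenylsilyloxy)propyl]-6-methyl-1,2-dioxane
Product: 15 (2S)-2-[(3S,6R)-6-[3-(tert-butyldiphenylsilyloxy)propyl]-6-methyl-1,2-dioxan-3-yl]propan-1-ol
Conditions: camphor-10-sulfonic acid (cat.), MeOH/CH2Cl2, 0 °C
Reagents that add atoms: none
Why: Selective desilylation: acid-catalysed methanolysis removes a primary TBS ether much faster than a primary TBDPS ether, and the dialkyl peroxide tolerates catalytic acid at this temperature.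

Step 12
Reactants: 15 (2S)-2-[(3S,6R)-6-[3-(tert-butyldiphenylsilyloxy)propyl]-6-methyl-1,2-dioxan-3-yl]propan-1-ol
Product: 17 (2R)-2-[(3S,6R)-6-[3-(tert-butyldiphenylsilyloxy)propyl]-6-methyl-1,2-dioxan-3-yl]propanoic acid, via aldehyde 16 (not isolated)
Conditions: TEMPO (2,2,6,6-tetramethylpiperidin-1-oxyl, cat.), PhI(OAc)2, MeCN/H2O, rt
Reagents that add atoms: water, O
Why: Oxoammonium-mediated oxidation takes the primary alcohol through aldehyde 16 and its hydrate to the acid under near-neutral conditions, so the α-stereocentre C2 should not epimerise and the β-peroxy group should not be eliminated.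

Step 13
Reactants: 17 (2R)-2-[(3S,6R)-6-[3-(tert-butyldiphenylsilyloxy)propyl]-6-methyl-1,2-dioxan-3-yl]propanoic acid
Product: 18 methyl (2R)-2-[(3S,6R)-6-[3-(tert-butyldiphenylsilyloxy)propyl]-6-methyl-1,2-dioxan-3-yl]propanoate
Conditions: Me3SiCHN2, toluene/MeOH, 0 °C
Reagents that add atoms: trimethylsilyldiazomethane, C[Si](C)(C)C=[N+]=[N-]
Why: Non-basic esterification of the acid with trimethylsilyldiazomethane in the presence of methanol, which touches neither C2 nor the peroxide.

Step 14
Reactants: 18 methyl (2R)-2-[(3S,6R)-6-[3-(tert-butyldiphenylsilyloxy)propyl]-6-methyl-1,2-dioxan-3-yl]propanoate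
Product: 19 methyl (2R)-2-[(3S,6R)-6-(3-hydroxypropyl)-6-methyl-1,2-dioxan-3-yl]propanoate
Conditions: HF·pyridine, pyridine, THF, 0 °C → rt
Reagents that add atoms: none
Why: Fluoride-mediated desilylation with buffered HF·pyridine, chosen over basic fluoride sources because the ester carries an α-hydrogen β to the peroxide.

Step 15
Reactants: 19 methyl (2R)-2-[(3S,6R)-6-(3-hydroxypropyl)-6-methyl-1,2-dioxan-3-yl]propanoate
Product: 20 methyl (2R)-2-[(3S,6S)-6-methyl-6-(3-oxopropyl)-1,2-dioxan-3-yl]propanoate
Conditions: TEMPO (cat.), PhI(OAc)2, CH2Cl2, rt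
Reagents that add atoms: none
Why: Oxoammonium oxidation of the primary alcohol in anhydrous solvent stops at the aldehyde; the C6 descriptor changes only through ligand priorities, not through any change in space.

Step 16
Reactants: 21 dihydro-β-ionone
Product: 22 2,4,6-tri(propan-2-yl)-N'-[4-(2,6,6-trimethylcyclohex-1-en-1-yl)butan-2-ylidene]benzenesulfonohydrazide
Conditions: 2,4,6-triisopropylbenzenesulfonohydrazide, MeOH, HCl (cat.), rt
Reagents that add atoms: 2,4,6-tri(propan-2-yl)benzenesulfonohydrazide, CC(C)c1cc(C(C)C)c(S(=O)(=O)NN)c(C(C)C)c1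
Why: Acid-catalysed condensation of the methyl ketone with the arylsulfonyl hydrazide gives the crystalline hydrazone required for the Shapiro reaction.

Step 17
Reactants: 22 2,4,6-tri(propan-2-yl)-N'-[4-(2,6,6-trimethylcyclohex-1-en-1-yl)butan-2-ylidene]benzenesulfonohydrazide + 20 methyl (2R)-2-[(3S,6S)-6-methyl-6-(3-oxopropyl)-1,2-dioxan-3-yl]propanoate
Product: 25 methyl (2R)-2-[(3S,6R)-6-[(3R)-3-hydroxy-4-methylidene-6-(2,6,6-trimethylcyclohex-1-en-1-yl)hexyl]-6-methyl-1,2-dioxan-3-yl]propanoate, via alkenyllithium 23 (not isolated), via dialkenylzinc 24 (not isolated)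
Conditions: 22, n-BuLi (2 equiv), THF, −78 → 0 °C; ZnBr2 (0.5 equiv), −78 → 0 °C; solvent exchange to toluene; N,N,N',N'-tetraethylethylenediamine, (2S)-(−)-3-exo-morpholinoisoborneol (10 mol %); then 20, 0 °C; aq. NH4Cl
Reagents that add atoms: none
Why: Shapiro reaction of the trisylhydrazone gives the 2-lithio-1-alkene on the methyl side, transmetalation gives the dialkenylzinc, and its amino-alcohol-catalysed 1,2-addition to the aldehyde sets the carbinol centre under catalyst control, the (−)-amino alcohol directing the alkenyl group to the Si face, which here corresponds to the (R)-alcohol; the diamine binds the lithium salts that would promote a racemic background addition, and organozinc reagents of this kind should leave the methyl ester and the dialkyl peroxide alone.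

Step 18
Reactants: 25 methyl (2R)-2-[(3S,6R)-6-[(3R)-3-hydroxy-4-methylidene-6-(2,6,6-trimethylcyclohex-1-en-1-yl)hexyl]-6-methyl-1,2-dioxan-3-yl]propanoate
Product: 26 (2R)-2-[(3S,6R)-6-[(3R)-3-hydroxy-4-methylidene-6-(2,6,6-trimethylcyclohex-1-en-1-yl)hexyl]-6-methyl-1,2-dioxan-3-yl]propanoic acid
Conditions: LiOH, THF/H2O, 0 °C → rt; then 1 M HCl to pH 3
Reagents that add atoms: LiOH, [Li+].[OH-]
Why: Ester hydrolysis (saponification) at low temperature followed by mild acidification; hydroxide attack at the ester carbonyl is expected to be faster than deprotonation at C2, so the C2 configuration and the peroxide ring should be retained.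

Compound list

1 | neryl acetate, (2Z)-3,7-dimethylocta-2,6-dien-1-yl acetate | CC(C)=CCC/C(C)=C\COC(C)=O | starting material
2 | (2Z)-3-methyl-6-oxohex-2-en-1-yl acetate (acetoxy aldehyde, not isolated) | O=CCC/C(C)=C\COC(C)=O | intermediate
3 | (2Z)-6-hydroxy-3-methylhex-2-en-1-yl acetate | OCCC/C(C)=C\COC(C)=O | intermediate
4 | (2Z)-6-(tert-butyldiphenylsilyloxy)-3-methylhex-2-en-1-yl acetate | CC(C)(C)[Si](c1ccccc1)(c1ccccc1)OCCC/C(C)=C\COC(C)=O | intermediate
5 | (2Z)-6-(tert-butyldiphenylsilyloxy)-3-methylhex-2-en-1-ol | CC(C)(C)[Si](c1ccccc1)(c1ccccc1)OCCC/C(C)=C\CO | intermediate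
6 | (2Z)-6-(tert-butyldiphenylsilyloxy)-3-methylhex-2-enal | CC(C)(C)[Si](c1ccccc1)(c1ccccc1)OCCC/C(C)=C\C=O | intermediate
7 | (2S)-3-bromo-2-methylpropan-1-ol | OC[C@H](C)CBr | starting material
8 | [(2S)-3-bromo-2-methylpropoxy](tert-butyl)dimethylsilane | CC(C)(C)[Si](C)(C)OC[C@H](C)CBr | intermediate
9 | 5-{[(2S)-3-(tert-butyldimethylsilyloxy)-2-methylpropyl]sulfanyl}-1-phenyl-1H-tetrazole | CC(C)(C)[Si](C)(C)OC[C@H](C)CSc1nnnn1-c1ccccc1 | intermediate
10 | 5-{[(2S)-3-(tert-butyldimethylsilyloxy)-2-methylpropyl]sulfonyl}-1-phenyl-1H-tetrazole | CC(C)(C)[Si](C)(C)OC[C@H](C)CS(=O)(=O)c1nnnn1-c1ccccc1 | intermediate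
11 | potassium (2S)-3-(tert-butyldimethylsilyloxy)-2-methyl-1-[(1-phenyl-1H-tetrazol-5-yl)sulfonyl]propan-1-ide (potassiated sulfone, not isolated) | CC(C)(C)[Si](C)(C)OC[C@H](C)[CH-]S(=O)(=O)c1nnnn1-c1ccccc1.[K+] | intermediate
12 | (2R,3E,5Z)-1-(tert-butyldimethylsilyloxy)-9-(tert-butyldiphenylsilyloxy)-2,6-dimethylnona-3,5-diene | CC(C)(C)[Si](C)(C)OC[C@H](C)/C=C/C=C(/C)CCCO[Si](c1ccccc1)(c1ccccc1)C(C)(C)C | intermediate
13 | (3S,6R)-3-[(2S)-1-(tert-butyldimethylsilyloxy)propan-2-yl]-6-[3-(tert-butyldiphenylsilyloxy)propyl]-6-methyl-3,6-dihydro-1,2-dioxine | CC(C)(C)[Si](c1ccccc1)(c1ccccc1)OCCC[C@]1(C)C=C[C@@H]([C@@H](C)CO[Si](C)(C)C(C)(C)C)OO1 | intermediate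
14 | (3S,6R)-3-[(2S)-1-(tert-butyldimethylsilyloxy)propan-2-yl]-6-[3-(tert-butyldiphenylsilyloxy)propyl]-6-methyl-1,2-dioxane | CC(C)(C)[Si](c1ccccc1)(c1ccccc1)OCCC[C@]1(C)CC[C@@H]([C@@H](C)CO[Si](C)(C)C(C)(C)C)OO1 | intermediate
15 | (2S)-2-[(3S,6R)-6-[3-(tert-butyldiphenylsilyloxy)propyl]-6-methyl-1,2-dioxan-3-yl]propan-1-ol | CC(C)(C)[Si](c1ccccc1)(c1ccccc1)OCCC[C@]1(C)CC[C@@H]([C@@H](C)CO)OO1 | intermediate
16 | (2R)-2-[(3S,6R)-6-[3-(tert-butyldiphenylsilyloxy)propyl]-6-methyl-1,2-dioxan-3-yl]propanal (not isolated) | CC(C)(C)[Si](c1ccccc1)(c1ccccc1)OCCC[C@]1(C)CC[C@@H]([C@@H](C)C=O)OO1 | intermediate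
17 | (2R)-2-[(3S,6R)-6-[3-(tert-butyldiphenylsilyloxy)propyl]-6-methyl-1,2-dioxan-3-yl]propanoic acid | CC(C)(C)[Si](c1ccccc1)(c1ccccc1)OCCC[C@]1(C)CC[C@@H]([C@@H](C)C(=O)O)OO1 | intermediate
18 | methyl (2R)-2-[(3S,6R)-6-[3-(tert-butyldiphenylsilyloxy)propyl]-6-methyl-1,2-dioxan-3-yl]propanoate | CC(C)(C)[Si](c1ccccc1)(c1ccccc1)OCCC[C@]1(C)CC[C@@H]([C@@H](C)C(=O)OC)OO1 | intermediate
19 | methyl (2R)-2-[(3S,6R)-6-(3-hydroxypropyl)-6-methyl-1,2-dioxan-3-yl]propanoate | OCCC[C@]1(C)CC[C@@H]([C@@H](C)C(=O)OC)OO1 | intermediate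
20 | methyl (2R)-2-[(3S,6S)-6-methyl-6-(3-oxopropyl)-1,2-dioxan-3-yl]propanoate | O=CCC[C@]1(C)CC[C@@H]([C@@H](C)C(=O)OC)OO1 | intermediate
21 | dihydro-β-ionone, 4-(2,6,6-trimethylcyclohex-1-en-1-yl)butan-2-one | CC(=O)CCC1=C(C)CCCC1(C)C | starting material
22 | 2,4,6-tri(propan-2-yl)-N'-[4-(2,6,6-trimethylcyclohex-1-en-1-yl)butan-2-ylidene]benzenesulfonohydrazide | CC(CCC1=C(C)CCCC1(C)C)=NNS(=O)(=O)c1c(C(C)C)cc(C(C)C)cc1C(C)C | intermediate
23 | [4-(2,6,6-trimethylcyclohex-1-en-1-yl)but-1-en-2-yl]lithium (not isolated) | [Li]C(=C)CCC1=C(C)CCCC1(C)C | intermediate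
24 | bis[4-(2,6,6-trimethylcyclohex-1-en-1-yl)but-1-en-2-yl]zinc (not isolated) | C=C(CCC1=C(C)CCCC1(C)C)[Zn]C(=C)CCC1=C(C)CCCC1(C)C | intermediate
25 | methyl (2R)-2-[(3S,6R)-6-[(3R)-3-hydroxy-4-methylidene-6-(2,6,6-trimethylcyclohex-1-en-1-yl)hexyl]-6-methyl-1,2-dioxan-3-yl]propanoate | C=C(CCC1=C(C)CCCC1(C)C)[C@H](O)CC[C@]1(C)CC[C@@H]([C@@H](C)C(=O)OC)OO1 | intermediate
26 | (2R)-2-[(3S,6R)-6-[(3R)-3-hydroxy-4-methylidene-6-(2,6,6-trimethylcyclohex-1-en-1-yl)hexyl]-6-methyl-1,2-dioxan-3-yl]propanoic acid | C=C(CCC1=C(C)CCCC1(C)C)[C@H](O)CC[C@]1(C)CC[C@@H]([C@@H](C)C(=O)O)OO1 | target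

Total step count: 18. Longest linear sequence: 14 steps (steps 1–4, 8–15, 17 and 18, from neryl acetate).

Steps most likely to fail

Step 9. What may go wrong: the two faces of the diene are attacked with little discrimination, because an E-alkene exerts only weak allylic strain on the C2 rotamers, so that the (3S,6R) and (3R,6S) cycloadducts would form in comparable amounts. Fallback: kinetic face selection is given up in favour of separating a crystalline derivative. Setting out from 12, step 9 is run as described and the unseparated cycloadducts are taken through steps 10 and 11. The mixed alcohols are acylated with 3,5-dinitrobenzoyl chloride and pyridine to give the (3S,6R)-configured 3,5-dinitrobenzoate F1 beside the (3R,6S)-configured 3,5-dinitrobenzoate F2. F1 is purified by fractional crystallisation or chromatography and methanolysed with K2CO3 in MeOH, which returns the route to 15.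

Step 17. What may go wrong: lithium salts left from the Shapiro reaction promote an uncatalysed addition, so that the carbinol centre is formed with poor face selectivity. Fallback: the stereocentre is set by reagent-controlled ketone reduction instead of during C–C bond formation. Setting out from 20 and 22, the dialkenylzinc 24 is added without amino alcohol to give 25 mixed with its carbinol epimer F3. The mixture is oxidised with Dess–Martin periodinane to the enone F4. Corey–Bakshi–Shibata reduction with (S)-2-methyl-CBS-oxazaborolidine and BH3·SMe2 at low temperature, the alkenyl group acting as the large substituent, should then return the single (R)-alcohol 25.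

Step 8. What may go wrong: loss of geometric purity, either by formation of the 3Z-alkene in the elimination or by base-induced isomerisation of the Z-enal before it is consumed. Fallback: the one-pot olefination is replaced by the classical Julia–Lythgoe sequence, whose reductive elimination should give the E-alkene whatever the configuration of the adduct. Setting out from 8, displacement with PhSO2Na in DMF gives the phenyl sulfone F5. Its lithio derivative (n-BuLi, THF, −78 °C) is added to 6 and the alkoxide is trapped with Ac2O to give the acetoxy sulfone F6 as a diastereomer mixture. SmI2 in THF/DMPU then removes sulfinate and acetate and brings the route back at 12.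

Further compounds

F1 | step 9 | (2S)-2-[(3S,6R)-6-[3-(tert-butyldiphenylsilyloxy)propyl]-6-methyl-1,2-dioxan-3-yl]propyl 3,5-dinitrobenzoate | CC(C)(C)[Si](c1ccccc1)(c1ccccc1)OCCC[C@]1(C)CC[C@@H]([C@@H](C)COC(=O)c2cc([N+](=O)[O-])cc([N+](=O)[O-])c2)OO1
F2 | step 9 | (2S)-2-[(3R,6S)-6-[3-(tert-butyldiphenylsilyloxy)propyl]-6-methyl-1,2-dioxan-3-yl]propyl 3,5-dinitrobenzoate | CC(C)(C)[Si](c1ccccc1)(c1ccccc1)OCCC[C@@]1(C)CC[C@H]([C@@H](C)COC(=O)c2cc([N+](=O)[O-])cc([N+](=O)[O-])c2)OO1
F3 | step 17 | methyl (2R)-2-[(3S,6R)-6-[(3S)-3-hydroxy-4-methylidene-6-(2,6,6-trimethylcyclohex-1-en-1-yl)hexyl]-6-methyl-1,2-dioxan-3-yl]propanoate | C=C(CCC1=C(C)CCCC1(C)C)[C@@H](O)CC[C@]1(C)CC[C@@H]([C@@H](C)C(=O)OC)OO1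
F4 | step 17 | methyl (2R)-2-[(3S,6S)-6-methyl-6-[4-methylidene-3-oxo-6-(2,6,6-trimethylcyclohex-1-en-1-yl)hexyl]-1,2-dioxan-3-yl]propanoate | C=C(CCC1=C(C)CCCC1(C)C)C(=O)CC[C@]1(C)CC[C@@H]([C@@H](C)C(=O)OC)OO1
F5 | step 8 | [(2S)-3-(benzenesulfonyl)-2-methylpropoxy](tert-butyl)dimethylsilane | CC(C)(C)[Si](C)(C)OC[C@H](C)CS(=O)(=O)c1ccccc1
F6 | step 8 | (2S,5Z)-3-(benzenesulfonyl)-1-(tert-butyldimethylsilyloxy)-9-(tert-butyldiphenylsilyloxy)-2,6-dimethylnon-5-en-4-yl acetate (mixture at C3 and C4) | CC(C)(C)[Si](C)(C)OC[C@H](C)C(S(=O)(=O)c1ccccc1)C(OC(C)=O)/C=C(/C)CCCO[Si](c1ccccc1)(c1ccccc1)C(C)(C)C
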